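Time is our yardstick here: every flask stands at the same temperature and every run is read out to 19 min, so one time serves to compare them.

| flask | substrate | coupling partner | catalyst | product | time |
|---|---|---|---|---|---|
| epsilon | 0.0800 M | 0.120 M | 0.00400 M |  |  |
| theta | 0.0480 M | 0.0880 M | 0.00400 M |  |  |
| beta | 0.0800 M | 0.120 M | 0.00400 M | 0.0240 M |  |
| alpha | 0.0800 M | 0.120 M | 0.0120 M |  |  |
| delta | 0.0800 M | 0.240 M | 0.00130 M |  | 19 min |

| run | time / min | [product] / M |
|---|---|---|
| epsilon run | 2.4 | 0.0077 |
| epsilon run | 4.8 | 0.0153 |
| epsilon run | 7.1 | 0.0202 |
| epsilon run | 9.5 | 0.0241 |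
| epsilon run | 12 | 0.0271 |
| epsilon run | 14 | 0.0287 |
| epsilon run | 17 | 0.0295 |
| epsilon run | 19 | 0.0305 |
| theta run | 2.4 | 0.0051 |
| theta run | 4.8 | 0.0120 |
| theta run | 7.1 | 0.0151 |
| theta run | 9.5 | 0.0199 |
| theta run | 12 | 0.0234 |
| theta run | 14 | 0.0235 |
| theta run | 17 | 0.0258 |
| theta run | 19 | 0.0245 |
| beta run | 2.4 | 0.0325 |
| beta run | 4.8 | 0.0389 |
| beta run | 7.1 | 0.0444 |
| beta run | 9.5 | 0.0480 |
| beta run | 12 | 0.0521 |
| beta run | 14 | 0.0535 |
| beta run | 17 | 0.0545 |
| beta run | 19 | 0.0554 |
| alpha run | 2.4 | 0.0218 |
| alpha run | 4.8 | 0.0393 |
| alpha run | 7.1 | 0.0479 |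
| alpha run | 9.5 | 0.0485 |
| alpha run | 12 | 0.0499 |
| alpha run | 14 | 0.0502 |
| alpha run | 17 | 0.0498 |
| alpha run | 19 | 0.0489 |

(scatter of a reading: 8 × 10⁻⁴ M)

- apparent order in [catalyst] of the starting rate, round the charge of the epsilon run (the rate where two percent of its substrate have turned into product)
- product in the delta run at 19 min, as a share of the substrate charged

- Overall: substrate + coupling partner -> product, with catalyst as catalyst.
- Constant volume, constant temperature.
- A reading of a species includes what of it is bound.
- An order is taken over about fifteen percent of the charge, up and down.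

We read the early rows of each table against the last row. In epsilon, the product at 4.8 min gives a starting rate of 0.00319 M min⁻¹. The last reading, 0.0305 M, is 38.1% of the substrate charged, and substrate is the limiting reagent, its charge being smaller than the coupling partner's. Epsilon thus has a reach time τ of 9.57 min, where τ is the product made by the last reading divided by the starting rate.

Theta, read the same way, starts at 0.00250 M min⁻¹ and ends at 0.0245 M, so its τ is 9.80 min. Its substrate charge is 0.600 of epsilon's, yet τ has barely moved.

Alpha bends early, so we take its first row, which gives 0.00908 M min⁻¹. Against epsilon, with 3.00 times the catalyst, that is an order in catalyst of 0.953, as a reading over a wide step. Alpha's τ is 5.38 min, shorter than epsilon's.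

Delta has epsilon's substrate but less catalyst and more coupling partner. Theta's rate is lower than epsilon's, with both its substrate and its partner charges lower; put wholly on the partner, that fall gives an order in partner of 0.783. The substrate may carry some of that fall, so we commit to 0.392, midway to zero. Our estimate of delta's starting rate is then 0.00143 M min⁻¹. Alpha, with more catalyst, had the shorter τ, so for the dilute delta flask we keep epsilon's τ as a cautious value. That gives an estimate of 0.0137 M at 19 min, or 17.1% of the substrate charged.

The forecast, holding that “dilute catalyst should live longer”, says 0.97 for the order and 20% for delta, which is higher than our share.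

The flask gives an order of 0.88 and 19.7% for delta, more than our share; that value is 0.0157 M of product.

    catalyst + substrate → catalyst-substrate complex (93.60 L mol⁻¹ min⁻¹)
    catalyst-substrate complex + coupling partner → product + catalyst (24.06 L mol⁻¹ min⁻¹)
    catalyst + substrate ⇌ idle catalyst-substrate complex, settled at all times (50.10 L mol⁻¹)
    2 substrate → homo dimer (2.838 L mol⁻¹ min⁻¹)

Early in epsilon the apparent order in substrate is 0.14. Delta's product over our starting rate gives a reach time of 11.0 min, against the 9.57 min we carried. On beta, the rate of 0.0035 M min⁻¹, taken where the product made equals two percent of epsilon's substrate, times epsilon's τ promises 0.0335 M of new product by 19 min, and the last reading, less the 0.0240 M added, shows 0.0314 M.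

The runs are calculated with made-up constants, noise included.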